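**Retrosynthetic overview**
- Ring A carries oxygen on three adjacent carbons (C7, C8, C8a) and hydrogen on C5 and C6. C6=C7–C8=C8a is therefore read as a 1-alkoxy-2-methoxy-3-silyloxybutadiene and C4a–C5 as a terminal alkyne, joined through O1–C2–C3–C4.
- Target 18 ⇐ silyl ether 17 ⇐ dienyne 15 by an intramolecular Diels–Alder reaction and DDQ dehydrogenation (bonds C4a–C8a and C5–C6).
- 15 ⇐ methyl ketone 14 ⇐ alkynol 7 + dimethoxy enone 13 (made from methyl methoxyacetate and methyl formate).
- 7 ⇐ lactone 5 (lactol, then alkyne homologation) ⇐ arylboronic acid 3 + furan-2(5H)-one; the rhodium-catalysed conjugate addition sets C3.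
- Ring order: ring B is bought as 1,2,3,4-tetramethoxybenzene; the oxygen ring and ring A are closed together in the last skeletal step.

Key step: step 9

Assumption: the (S)-BINAP–rhodium catalyst is taken to add the aryl group to furan-2(5H)-one with the same facial sense as to cyclic enones and six-membered unsaturated lactones, which gives the (S)-lactone; if the opposite sense were found, (R)-BINAP would be used.

**Route**

Step 1
Reactants: 1 1,2,3,4-tetramethoxybenzene
Product: 3 (2,3,4,5-tetramethoxyphenyl)boronic acid, via aryllithium 2 (not isolated)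
Conditions: n-BuLi, TMEDA, THF, 0 °C; B(Oi-Pr)3, −78 °C → rt; 1 M HCl
Reagents that add atoms: triisopropyl borate, CC(C)OB(OC(C)C)OC(C)C; water, O
Why: Directed ortho-lithiation removes one of the two equivalent ring protons, each flanked by a methoxy group, and the aryllithium is trapped by the borate and hydrolysed to the boronic acid (lithiation–borylation).

Step 2
Reactants: 3 (2,3,4,5-tetramethoxyphenyl)boronic acid (excess); 4 furan-2(5H)-one
Product: 5 (4S)-4-(2,3,4,5-tetramethoxyphenyl)oxolan-2-one
Conditions: [Rh(OH)((S)-binap)]2 (1.5 mol %), dioxane/H2O 10:1, 50 °C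
Reagents that add atoms: none
Why: Hayashi–Miyaura rhodium-catalysed asymmetric 1,4-addition, in which the aryl–rhodium species carrying (S)-BINAP inserts the butenolide double bond on one enantioface and the rhodium enolate is hydrolysed, so that the ligand sets the stereocentre (the future C3) as S.

Step 3
Reactants: 5 (4S)-4-(2,3,4,5-tetramethoxyphenyl)oxolan-2-one
Product: 6 (4S)-4-(2,3,4,5-tetramethoxyphenyl)oxolan-2-ol (mixture of anomers)
Conditions: i-Bu2AlH, CH2Cl2, −78 °C; aq. KNaC4H4O6
Reagents that add atoms: none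
Why: Partial reduction of a lactone by i-Bu2AlH at low temperature stops at the aluminium hemiacetal, which gives the lactol on work-up; the stereocentre is remote from the reacting carbonyl.

Step 4
Reactants: 6 (4S)-4-(2,3,4,5-tetramethoxyphenyl)oxolan-2-ol
Product: 7 (2S)-2-(2,3,4,5-tetramethoxyphenyl)pent-4-yn-1-ol
Conditions: dimethyl (1-diazo-2-oxopropyl)phosphonate, K2CO3, MeOH, 0 °C → rt
Reagents that add atoms: dimethyl (1-diazo-2-oxopropyl)phosphonate, CC(=O)C(=[N+]=[N-])P(=O)(OC)OC
Why: Seyferth–Gilbert homologation in its Ohira–Bestmann form: the lactol is in equilibrium with the open hydroxy aldehyde, whose formyl group is converted by the diazomethylphosphonate anion into the terminal alkyne while the primary hydroxyl (the future O1) is set free; the stereocentre is β to the aldehyde and cannot epimerise.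

Step 5
Reactants: 8 methyl methoxyacetate; 9 methyl formate
Product: 11 methyl (2Z)-2,3-dimethoxyprop-2-enoate, via sodium formyl enolate 10 (not isolated)
Conditions: NaOMe, THF, 0 °C → rt; then Me2SO4, DMF, rt
Reagents that add atoms: dimethyl sulfate, COS(=O)(=O)OC
Why: Crossed Claisen condensation (only 8 can enolise, 9 can only accept) gives the stabilised sodium formyl enolate, which the hard electrophile Me2SO4 alkylates on oxygen; the isomer with the 3-methoxy group trans to the ester is expected to predominate, and any geometric mixture converges under the reversible exchange of step 7.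

Step 6
Reactants: 11 methyl (2Z)-2,3-dimethoxyprop-2-enoate
Product: 13 (3Z)-3,4-dimethoxybut-3-en-2-one, via Weinreb amide 12 (not isolated)
Conditions: MeNH(OMe)·HCl, i-PrMgCl, THF, −20 °C; then MeMgBr, −20 → 0 °C; aq. NH4Cl
Reagents that add atoms: methylmagnesium bromide, C[Mg]Br; N,O-dimethylhydroxylamine hydrochloride, CNOC.Cl (its atoms stay only in intermediate 12)
Why: Weinreb ketone synthesis run in one pot: the magnesium amide of N,O-dimethylhydroxylamine converts the ester into amide 12, whose chelated tetrahedral adduct with MeMgBr resists a second addition, and, as with vinylogous esters in general, 1,2-addition to the carbonyl is preferred over attack at the alkoxy-bearing carbon.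

Step 7
Reactants: 7 (2S)-2-(2,3,4,5-tetramethoxyphenyl)pent-4-yn-1-ol; 13 (3Z)-3,4-dimethoxybut-3-en-2-one (3 equiv)
Product: 14 (3Z)-3-methoxy-4-{[(2S)-2-(2,3,4,5-tetramethoxyphenyl)pent-4-yn-1-yl]oxy}but-3-en-2-one
Conditions: PPTS (10 mol %), PhMe, 5 Å molecular sieves, 80 °C
Reagents that add atoms: none
Why: Acid-catalysed alkoxy exchange of a β-alkoxy enone (vinylogous transesterification by addition of the alcohol to the protonated enone and loss of methanol), driven by excess 13 and removal of methanol; the exchange is reversible and should settle on the isomer with the new alkoxy group trans to the acetyl group, which is the geometry the cycloaddition needs, and the stereocentre of 7 is untouched.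

Step 8
Reactants: 14 (3Z)-3-methoxy-4-{[(2S)-2-(2,3,4,5-tetramethoxyphenyl)pent-4-yn-1-yl]oxy}but-3-en-2-one
Product: 15 tert-butyl{[(3Z)-3-methoxy-4-{[(2S)-2-(2,3,4,5-tetramethoxyphenyl)pent-4-yn-1-yl]oxy}buta-1,3-dien-2-yl]oxy}dimethylsilane
Conditions: TBSOTf, Et3N, CH2Cl2, −78 → 0 °C
Reagents that add atoms: tert-butyldimethylsilyl trifluoromethanesulfonate, CC(C)(C)[Si](C)(C)OS(=O)(=O)C(F)(F)F
Why: Soft enolisation of the methyl ketone with a silyl triflate and a tertiary amine (the standard way to make Danishefsky-type 2-silyloxydienes): the methyl group is the only enolisable position, the terminal alkyne is not deprotonated by Et3N, and the enol ether geometry is retained.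

Step 9
Reactants: 15 tert-butyl{[(3Z)-3-methoxy-4-{[(2S)-2-(2,3,4,5-tetramethoxyphenyl)pent-4-yn-1-yl]oxy}buta-1,3-dien-2-yl]oxy}dimethylsilane
Product: 17 tert-butyl{[(3S)-8-methoxy-3-(2,3,4,5-tetramethoxyphenyl)-3,4-dihydro-2H-chromen-7-yl]oxy}dimethylsilane, via cyclohexadiene cycloadduct 16 (not isolated)
Conditions: PhMe (0.01 M, degassed), 2,6-di-tert-butyl-4-methylpyridine (0.2 equiv), base-washed sealed tube, 190 °C; then DDQ (1.1 equiv), 0 °C → rt
Reagents that add atoms: none
Why: Proposed new method: on heating, the diene C6=C7–C8=C8a of 15 should add across the tethered alkyne C4a≡C5 in a concerted, asynchronous [4+2] cycloaddition (the nucleophilic terminus C6 bonds to the terminal alkyne carbon C5, and C8a bonds to C4a) to give 1,4-cyclohexadiene 16; DDQ then abstracts the doubly allylic, oxygen-stabilised hydride at C8a and the oxocarbenium ion loses a proton from C6 to give the arene. The closest known reaction type is the thermal intramolecular Diels–Alder reaction of silyloxydienes with tethered alkynes followed by quinone dehydrogenation to a benzene ring; new here is a 1-alkoxy-2-methoxy-3-silyloxydiene tethered through its own C1 oxygen to an unactivated terminal alkyne. The oxygen ring closes as a six-membered ring because the four-atom tether O1–C2–C3–C4 joins the diene terminus C8a to the internal alkyne carbon C4a (fused, type 1 mode), and ring A is the six-membered ring of the cycloadduct itself. No stereocentre made here survives: C8a of 16 is flattened on aromatisation, and C3, set in step 2, lies outside the reacting atoms. The step needs regiochemistry, which the tether fixes; the (Z) enol ether geometry that places O1 on the outer position of the s-cis diene, which steps 7 and 8 deliver; and dehydrogenation faster than loss of the C8a alkoxide, which is secured by keeping the thermal stage free of acid and adding DDQ cold only after the cycloaddition.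

Step 10
Reactants: 17 tert-butyl{[(3S)-8-methoxy-3-(2,3,4,5-tetramethoxyphenyl)-3,4-dihydro-2H-chromen-7-yl]oxy}dimethylsilane
Product: 18 (3S)-8-methoxy-3-(2,3,4,5-tetramethoxyphenyl)-3,4-dihydro-2H-chromen-7-ol
Conditions: Bu4NF, AcOH, THF, 0 °C
Reagents that add atoms: none
Why: Fluoride-mediated cleavage of an aryl silyl ether, buffered with acetic acid so that the electron-rich phenoxide is not exposed to base and air; the methyl ethers, the ring ether and C3 are inert.

**Compound list**
1 | 1,2,3,4-tetramethoxybenzene | COc1ccc(OC)c(OC)c1OC | starting material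
2 | (2,3,4,5-tetramethoxyphenyl)lithium | [Li]c1cc(OC)c(OC)c(OC)c1OC | intermediate
3 | (2,3,4,5-tetramethoxyphenyl)boronic acid | OB(O)c1cc(OC)c(OC)c(OC)c1OC | intermediate
4 | furan-2(5H)-one | O=C1C=CCO1 | starting material
5 | (4S)-4-(2,3,4,5-tetramethoxyphenyl)oxolan-2-one | O=C1C[C@H](CO1)c1cc(OC)c(OC)c(OC)c1OC | intermediate
6 | (4S)-4-(2,3,4,5-tetramethoxyphenyl)oxolan-2-ol, anomer mixture | OC1C[C@H](CO1)c1cc(OC)c(OC)c(OC)c1OC | intermediate
7 | (2S)-2-(2,3,4,5-tetramethoxyphenyl)pent-4-yn-1-ol | OC[C@@H](CC#C)c1cc(OC)c(OC)c(OC)c1OC | intermediate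
8 | methyl methoxyacetate | COCC(=O)OC | starting material
9 | methyl formate | COC=O | starting material
10 | sodium 2,3-dimethoxy-3-oxoprop-1-en-1-olate (sodium formyl enolate, geometry not defined) | COC(=O)C(OC)=C[O-].[Na+] | intermediate
11 | methyl (2Z)-2,3-dimethoxyprop-2-enoate | COC(=O)/C(OC)=C/OC | intermediate
12 | (2Z)-N,2,3-trimethoxy-N-methylprop-2-enamide (Weinreb amide) | CON(C)C(=O)/C(OC)=C/OC | intermediate
13 | (3Z)-3,4-dimethoxybut-3-en-2-one | CC(=O)/C(OC)=C/OC | intermediate
14 | (3Z)-3-methoxy-4-{[(2S)-2-(2,3,4,5-tetramethoxyphenyl)pent-4-yn-1-yl]oxy}but-3-en-2-one | CC(=O)/C(OC)=C/OC[C@@H](CC#C)c1cc(OC)c(OC)c(OC)c1OC | intermediate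
15 | tert-butyl{[(3Z)-3-methoxy-4-{[(2S)-2-(2,3,4,5-tetramethoxyphenyl)pent-4-yn-1-yl]oxy}buta-1,3-dien-2-yl]oxy}dimethylsilane | C=C(O[Si](C)(C)C(C)(C)C)/C(OC)=C/OC[C@@H](CC#C)c1cc(OC)c(OC)c(OC)c1OC | intermediate
16 | (3S)-7-[(tert-butyldimethylsilyl)oxy]-8-methoxy-3-(2,3,4,5-tetramethoxyphenyl)-3,4,6,8a-tetrahydro-2H-chromene, both C8a epimers | COc1cc([C@H]2COC3C(OC)=C(O[Si](C)(C)C(C)(C)C)CC=C3C2)c(OC)c(OC)c1OC | intermediate
17 | tert-butyl{[(3S)-8-methoxy-3-(2,3,4,5-tetramethoxyphenyl)-3,4-dihydro-2H-chromen-7-yl]oxy}dimethylsilane | COc1cc([C@H]2COc3c(ccc(O[Si](C)(C)C(C)(C)C)c3OC)C2)c(OC)c(OC)c1OC | intermediate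
18 | (3S)-8-methoxy-3-(2,3,4,5-tetramethoxyphenyl)-3,4-dihydro-2H-chromen-7-ol | COc1cc([C@H]2COc3c(ccc(O)c3OC)C2)c(OC)c(OC)c1OC | target

**Step count**
Total: 10 steps. Longest linear sequence: 8 steps (1, 2, 3, 4, 7, 8, 9, 10); steps 5 and 6 form the side branch to enone 13.

**Steps most likely to fail**

Step 9. The cycloaddition of the electron-rich diene onto an unactivated alkyne may be too slow to compete with thermal degradation of the silyl dienol ether. Alternatively, the cycloadduct may lose the C8a alkoxide and aromatise with opening of the oxygen ring before DDQ acts. The fallback uses known chemistry, sets out from boronic acid 3 and rejoins the route at target 18; ring A is brought in ready-made instead of being built. Commercial 1-(2,4-dihydroxy-3-methoxyphenyl)ethan-1-one is benzylated at the non-chelated 4-hydroxyl (BnBr, K2CO3, acetone) to 1-[4-(benzyloxy)-2-hydroxy-3-methoxyphenyl]ethan-1-one F1. This is condensed with DMF dimethyl acetal to the enaminone (2E)-1-[4-(benzyloxy)-2-hydroxy-3-methoxyphenyl]-3-(dimethylamino)prop-2-en-1-one F2 and cyclised with iodine to 7-(benzyloxy)-3-iodo-8-methoxy-4H-chromen-4-one F3. Suzuki–Miyaura coupling of F3 with 3 (Pd(PPh3)4, Na2CO3, DME/H2O) should give the isoflavone 7-(benzyloxy)-8-methoxy-3-(2,3,4,5-tetramethoxyphenyl)-4H-chromen-4-one F4. Asymmetric transfer hydrogenation (RuCl[(S,S)-TsDPEN](p-cymene), HCO2H/Et3N; the antipode expected from the usual model for aryl ketones) reduces the C2=C3 bond and then the ketone, with dynamic kinetic resolution at the enolisable C3. This should give the cis alcohol (3S,4S)-7-(benzyloxy)-8-methoxy-3-(2,3,4,5-tetramethoxyphenyl)-3,4-dihydro-2H-chromen-4-ol F5. Hydrogenolysis (H2, Pd/C (palladium on carbon), EtOH/AcOH) then removes the benzylic C4 hydroxyl and the benzyl ether to give 18.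

Step 2. Protodeboronation of the hindered, electron-rich boronic acid may outrun transmetalation to rhodium, or the facial selectivity on the five-membered lactone may be insufficient. The fallback sets out from 3 and rejoins at lactone 5; the C–C bond is made without asymmetry and the stereocentre is set by reduction. Suzuki–Miyaura coupling of 3 with commercial 4-bromofuran-2(5H)-one (Pd(PPh3)4, K2CO3, THF/H2O) should give 4-(2,3,4,5-tetramethoxyphenyl)furan-2(5H)-one F6. Copper hydride-catalysed asymmetric conjugate reduction (CuCl, NaOt-Bu, p-Tol-BINAP of the antipode that gives the S lactone, polymethylhydrosiloxane, t-BuOH, PhMe) then delivers 5.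

Step 7. The alkoxy exchange may stall at equilibrium or give a mixture of enol ether isomers, and the transient oxocarbenium ion may be captured by the electron-rich ring B (oxa-Pictet–Spengler closure). The fallback sets out from alkynol 7 and rejoins at enone 14; the enol ether is made under neutral conditions and the methyl ketone afterwards. Sodium enolate 10 is acidified to methyl 3-hydroxy-2-methoxyprop-2-enoate F7. Mitsunobu O-alkylation of F7 with 7 (PPh3, DIAD, THF) should give methyl (2Z)-2-methoxy-3-{[(2S)-2-(2,3,4,5-tetramethoxyphenyl)pent-4-yn-1-yl]oxy}prop-2-enoate F8. Conversion into the Weinreb amide (2Z)-N,2-dimethoxy-N-methyl-3-{[(2S)-2-(2,3,4,5-tetramethoxyphenyl)pent-4-yn-1-yl]oxy}prop-2-enamide F9 (MeNH(OMe)·HCl, i-PrMgCl, THF, −20 °C) and addition of MeMgBr (−40 → 0 °C) give 14.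

Further compounds
F1 | step 9 | 1-[4-(benzyloxy)-2-hydroxy-3-methoxyphenyl]ethan-1-one | CC(=O)c1ccc(OCc2ccccc2)c(OC)c1O
F2 | step 9 | (2E)-1-[4-(benzyloxy)-2-hydroxy-3-methoxyphenyl]-3-(dimethylamino)prop-2-en-1-one | CN(C)/C=C/C(=O)c1ccc(OCc2ccccc2)c(OC)c1O
F3 | step 9 | 7-(benzyloxy)-3-iodo-8-methoxy-4H-chromen-4-one | COc1c(OCc2ccccc2)ccc2c(=O)c(I)coc12
F4 | step 9 | 7-(benzyloxy)-8-methoxy-3-(2,3,4,5-tetramethoxyphenyl)-4H-chromen-4-one | COc1cc(-c2coc3c(OC)c(OCc4ccccc4)ccc3c2=O)c(OC)c(OC)c1OC
F5 | step 9 | (3S,4S)-7-(benzyloxy)-8-methoxy-3-(2,3,4,5-tetramethoxyphenyl)-3,4-dihydro-2H-chromen-4-ol | COc1cc([C@H]2COc3c(OC)c(OCc4ccccc4)ccc3[C@H]2O)c(OC)c(OC)c1OC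
F6 | step 2 | 4-(2,3,4,5-tetramethoxyphenyl)furan-2(5H)-one | O=C1C=C(CO1)c1cc(OC)c(OC)c(OC)c1OC
F7 | step 7 | methyl 3-hydroxy-2-methoxyprop-2-enoate | COC(=O)C(OC)=CO
F8 | step 7 | methyl (2Z)-2-methoxy-3-{[(2S)-2-(2,3,4,5-tetramethoxyphenyl)pent-4-yn-1-yl]oxy}prop-2-enoate | COC(=O)/C(OC)=C/OC[C@@H](CC#C)c1cc(OC)c(OC)c(OC)c1OC
F9 | step 7 | (2Z)-N,2-dimethoxy-N-methyl-3-{[(2S)-2-(2,3,4,5-tetramethoxyphenyl)pent-4-yn-1-yl]oxy}prop-2-enamide | CON(C)C(=O)/C(OC)=C/OC[C@@H](CC#C)c1cc(OC)c(OC)c(OC)c1OC
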